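**Plan**

Retrosynthetic cuts, in order: first the C8–C(=O) bond, which releases the enone and ring C as a cinnamic Weinreb amide. Next the two C2–CH3 bonds and the O1–C2 ether bond, tracing the gem-dimethyl ether back to a lactone carbonyl. Last, C3–C4 and the lactone O1–C2 acyl bond.
Enabling feature: in ring B, C4 is a bare benzylic CH2 on C4a, and both ring A neighbours of C4a (C5 and C8a) carry oxygen. The unit O1–C8a–C4a–C4 is therefore a masked ortho-quinone methide, and the carbinol stereocentre C3 next to C4 matches the alpha-carbon of a glycolic acid enolate.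
Forward: ring A is bought. Ring B is closed first as a chroman-2-one by a catalytic (4+2) annulation, opened by double methyl addition at C2, and closed again as the 2,2-dimethylchroman. C8 is then brominated, lithiated and acylated, which brings in the enone and ring C.
Stereochemistry: C3 (S) is the only stereocentre. It is set in the annulation by the chiral isothiourea (R)-2-phenyl-2,3-dihydroimidazo[2,1-b]benzothiazole, and no later step breaks a bond to it. The E-alkene comes from a Horner–Wadsworth–Emmons reaction.
O5 travels as a benzyl ether so that only one phenol is present in the annulation. It is later exchanged for a bulky silyl ether that steers substitution from C6 to C8.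

Key step: step 5

Assumption: the sense of induction follows the accepted model for isothiourea-bound (Z)-ammonium enolates (coplanar 1,5-O···S contact, bond formation anti to the catalyst phenyl group), which pairs the (R)-catalyst with (S)-configured C3; both catalyst enantiomers are commercial.

**Route**

Step 1
Reactants: 1 2,4,6-trimethoxybenzaldehyde
Product: 2 2,6-dihydroxy-4-methoxybenzaldehyde
Conditions: AlCl3 (5 equiv), CH2Cl2, 0 °C → reflux; then 1 M HCl
Reagents that add atoms: none
Why: Chelation-directed Lewis-acid cleavage of aryl methyl ethers, in which AlCl3 bridges the aldehyde oxygen and an ortho methoxy oxygen, so chloride removes only the two ortho methyl groups and the para methoxy group (the future C7–OMe) stays.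

Step 2
Reactants: 2 2,6-dihydroxy-4-methoxybenzaldehyde
Product: 3 2-(benzyloxy)-6-hydroxy-4-methoxybenzaldehyde
Conditions: BnBr (1.05 equiv), K2CO3 (1.1 equiv), acetone, reflux
Reagents that add atoms: benzyl bromide, BrCc1ccccc1
Why: Williamson ether synthesis that should stop at mono-alkylation, because after the first benzylation the remaining phenol is locked in a strong hydrogen bond to the aldehyde and reacts far more slowly with a weak base and one equivalent of halide.

Step 3
Reactants: 3 2-(benzyloxy)-6-hydroxy-4-methoxybenzaldehyde
Product: 4 3-(benzyloxy)-2-(hydroxymethyl)-5-methoxyphenol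
Conditions: NaBH4 (1 equiv), THF/MeOH, 0 °C; aq. NH4Cl
Reagents that add atoms: none
Why: Borohydride reduction of an aldehyde, kept cold and short so that the electron-rich salicyl alcohol does not lose hydroxide and get reduced further to the methyl compound.

Step 4
Reactants: 4 3-(benzyloxy)-2-(hydroxymethyl)-5-methoxyphenol
Product: 5 3-(benzyloxy)-5-methoxy-2-(tosylmethyl)phenol
Conditions: p-TolSO2Na (3 equiv), HCO2H/H2O/THF, rt
Reagents that add atoms: sodium p-toluenesulfinate, Cc1ccc(cc1)S(=O)[O-].[Na+]
Why: SN1-type dehydrative sulfonylation of a salicyl alcohol, in which the trioxygenated benzylic position ionises under weak acid and the soft sulfur nucleophile, held in excess, should capture it faster than a second arene can, giving a storable sulfone.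

Step 5
Reactants: 5 3-(benzyloxy)-5-methoxy-2-(tosylmethyl)phenol; 6 (benzyloxy)acetic acid
Product: 10 (S)-3,5-bis(benzyloxy)-7-methoxychroman-2-one, via mixed anhydride 7 (not isolated), via ortho-quinone methide 8 (not isolated), via ammonium enolate 9 (not isolated)
Conditions: 6 (2 equiv), t-BuCOCl (2 equiv), iPr2NEt (3 equiv), CH2Cl2, 0 °C, 30 min; then 5, (R)-2-phenyl-2,3-dihydroimidazo[2,1-b]benzothiazole (10 mol %), Cs2CO3 (2.5 equiv), −20 °C → rt
Reagents that add atoms: none
Why: Proposed new method: t-BuCOCl converts 6 into mixed anhydride 7, whose less hindered carbonyl N-acylates the isothiourea, and deprotonation gives the (Z)-ammonium enolate 9, while Cs2CO3 deprotonates the one free phenol of 5 and sulfinate leaves (E1cB) to unveil ortho-quinone methide 8. The enolate carbon (C3) adds to the exocyclic CH2 (C4) of 8 in a Michael addition driven by rearomatisation of ring A, and the aryloxide O1 thus formed attacks the acyl ammonium carbonyl (C2) in a 6-exo-trig acyl substitution that closes ring B and releases the catalyst. The closest known reaction type is the isothiourea- or carbene-catalysed Michael addition–lactonisation of arylacetic acid enolates with ortho-quinone methides generated in situ from 2-(sulfonylmethyl)phenols, and alpha-benzyloxy ammonium enolates are known from cinchona-alkaloid-catalysed cycloadditions of benzyloxyacetyl chloride, so only the pairing of an alpha-alkoxy enolate with an isothiourea and a quinone methide is new; the inductive pull of the ether oxygen should keep the acyl ammonium alpha-proton within reach of iPr2NEt. C3 is the only new stereocentre and is controlled by the catalyst: the 1,5-O···S contact holds enolate and isothiouronium coplanar, the pseudoaxial phenyl group covers one face, and bond formation on the open face of the (Z)-enolate bound to the (R)-catalyst should give (S). The step needs enantioface selectivity at the enolate only (the CH2 terminus creates no stereocentre), formation of a single quinone methide and C–C bond formation ahead of phenol O-acylation; the O5 benzyl ether secures the last two, since it leaves one phenol that is consumed by rapid sulfinate loss from the electron-rich ring and removes a second acidic OH that would turn the quinone methide into a poorly electrophilic anion. A heterogeneous base, low temperature and prompt work-up should protect the alpha-alkoxy aryl ester 10 from enolisation at C3.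

Step 6
Reactants: 10 (S)-3,5-bis(benzyloxy)-7-methoxychroman-2-one
Product: 12 (S)-3-(benzyloxy)-2-[2-(benzyloxy)-3-hydroxy-3-methylbutyl]-5-methoxyphenol, via methyl ketone 11 (not isolated)
Conditions: anhydrous CeCl3 (4 equiv), MeLi (4 equiv), THF, −78 °C, 1 h; then 10, −78 → −40 °C; aq. NH4Cl
Reagents that add atoms: methyllithium, [Li]C
Why: Double 1,2-addition of an organocerium reagent to an aryl ester, in which the first methyl expels aryloxide O1 to give ketone 11, the second gives the tertiary alkoxide, and the low basicity of the cerium reagent should avoid enolisation at C3 in both 10 and 11, so the configuration is kept.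

Step 7
Reactants: 12 (S)-3-(benzyloxy)-2-[2-(benzyloxy)-3-hydroxy-3-methylbutyl]-5-methoxyphenol
Product: 13 (S)-3,5-bis(benzyloxy)-7-methoxy-2,2-dimethylchroman
Conditions: p-TsOH·H2O (10 mol %), toluene, 50 °C
Reagents that add atoms: none
Why: Acid-catalysed cyclodehydration of a 2-(3-hydroxy-3-methylbutyl)phenol, the classical closure of 2,2-dimethylchromans, in which the tertiary alcohol ionises at C2, the nearby electron-rich phenol O1 captures the cation in a six-membered closure, and no bond to C3 is broken, so (S) is retained.

Step 8
Reactants: 13 (S)-3,5-bis(benzyloxy)-7-methoxy-2,2-dimethylchroman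
Product: 14 (S)-7-methoxy-2,2-dimethylchroman-3,5-diol
Conditions: H2 (1 atm), Pd(OH)2/C, EtOAc/EtOH, rt
Reagents that add atoms: none
Why: Catalytic hydrogenolysis of both benzyl ethers in one operation, placed before the enone exists and safe for the chroman because none of its own C–O bonds is benzylic.

Step 9
Reactants: 14 (S)-7-methoxy-2,2-dimethylchroman-3,5-diol
Product: 15 (S)-3,5-bis[(tert-butyldimethylsilyl)oxy]-7-methoxy-2,2-dimethylchroman
Conditions: TBSOTf (2.6 equiv), 2,6-lutidine (4 equiv), CH2Cl2, 0 °C → rt
Reagents that add atoms: tert-butyldimethylsilyl trifluoromethanesulfonate, CC(C)(C)[Si](C)(C)OS(=O)(=O)C(F)(F)F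
Why: Silyl ether formation with a silyl triflate, reactive enough for the hindered C3 carbinol beside the quaternary C2, which removes both acidic protons before the organolithium step and places a bulky group next to C6.

Step 10
Reactants: 15 (S)-3,5-bis[(tert-butyldimethylsilyl)oxy]-7-methoxy-2,2-dimethylchroman
Product: 16 (S)-8-bromo-3,5-bis[(tert-butyldimethylsilyl)oxy]-7-methoxy-2,2-dimethylchroman
Conditions: NBS (1.0 equiv), CH2Cl2, −78 → −20 °C, dark
Reagents that add atoms: N-bromosuccinimide, O=C1CCC(=O)N1Br
Why: Electrophilic aromatic bromination in which C6 and C8 are each activated by three oxygens, but C6 lies between OMe and the bulky silyl ether while C8 sits beside the tied-back ring oxygen O1, in line with the C8 preference well known for NBS bromination of 5,7-di-O-protected flavan-3-ols.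

Step 11
Reactants: 17 4-[(tert-butyldimethylsilyl)oxy]benzaldehyde; 18 diethyl {2-[methoxy(methyl)amino]-2-oxoethyl}phosphonate
Product: 19 (E)-3-{4-[(tert-butyldimethylsilyl)oxy]phenyl}-N-methoxy-N-methylprop-2-enamide
Conditions: 18, NaH (1.1 equiv), THF, 0 °C; then 17, 0 °C → rt
Reagents that add atoms: none
Why: Horner–Wadsworth–Emmons olefination with a stabilised amide phosphonate, which should give the E-alkene with an aromatic aldehyde and leaves the aryl silyl ether untouched under anhydrous conditions.

Step 12
Reactants: 16 (S)-8-bromo-3,5-bis[(tert-butyldimethylsilyl)oxy]-7-methoxy-2,2-dimethylchroman; 19 (E)-3-{4-[(tert-butyldimethylsilyl)oxy]phenyl}-N-methoxy-N-methylprop-2-enamide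
Product: 21 (E)-1-{(3S)-3,5-bis[(tert-butyldimethylsilyl)oxy]-7-methoxy-2,2-dimethylchroman-8-yl}-3-{4-[(tert-butyldimethylsilyl)oxy]phenyl}prop-2-en-1-one, via aryllithium 20 (not isolated)
Conditions: n-BuLi (1.05 equiv), THF, −78 °C, 20 min; then 19 (1.3 equiv), −78 → −20 °C; aq. NH4Cl
Reagents that add atoms: none
Why: Bromine–lithium exchange followed by Weinreb ketone synthesis, in which exchange at −78 °C outruns any attack on the silyl ethers, the hard aryllithium 20 adds 1,2 to the amide carbonyl, and N-methoxy chelation withholds the ketone until work-up, so neither over-addition nor conjugate addition to the enone should occur.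

Step 13
Reactants: 21 (E)-1-{(3S)-3,5-bis[(tert-butyldimethylsilyl)oxy]-7-methoxy-2,2-dimethylchroman-8-yl}-3-{4-[(tert-butyldimethylsilyl)oxy]phenyl}prop-2-en-1-one
Product: 22 (E)-1-[(3S)-3,5-dihydroxy-7-methoxy-2,2-dimethylchroman-8-yl]-3-(4-hydroxyphenyl)prop-2-en-1-one (CNP0122093.2)
Conditions: HF·pyridine, pyridine/THF, 0 °C → rt
Reagents that add atoms: none
Why: Fluoride-mediated cleavage of all three silyl ethers, driven by Si–F bond formation, under mildly acidic conditions that spare the enone, the methyl ether and the chroman, while flavanone formation is impossible because both positions ortho to the ketone are etherified (O1 and OMe).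

**Compound list**

1 | 2,4,6-trimethoxybenzaldehyde | COc1cc(OC)c(C=O)c(OC)c1 | starting material
2 | 2,6-dihydroxy-4-methoxybenzaldehyde | COc1cc(O)c(C=O)c(O)c1 | intermediate
3 | 2-(benzyloxy)-6-hydroxy-4-methoxybenzaldehyde | COc1cc(O)c(C=O)c(OCc2ccccc2)c1 | intermediate
4 | 3-(benzyloxy)-2-(hydroxymethyl)-5-methoxyphenol | COc1cc(O)c(CO)c(OCc2ccccc2)c1 | intermediate
5 | 3-(benzyloxy)-5-methoxy-2-(tosylmethyl)phenol | COc1cc(O)c(CS(=O)(=O)c2ccc(C)cc2)c(OCc2ccccc2)c1 | intermediate
6 | (benzyloxy)acetic acid | OC(=O)COCc1ccccc1 | starting material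
7 | (benzyloxy)acetic pivalic anhydride (not isolated) | CC(C)(C)C(=O)OC(=O)COCc1ccccc1 | intermediate
8 | 5-(benzyloxy)-3-methoxy-6-methylidenecyclohexa-2,4-dien-1-one, the ortho-quinone methide (not isolated) | C=C1C(=O)C=C(OC)C=C1OCc1ccccc1 | intermediate
9 | (Z)-ammonium enolate of the (benzyloxy)acetyl group on N1 of the (R)-isothiourea (not isolated) | [O-]/C(=C\OCc1ccccc1)[N+]1=C2Sc3ccccc3N2C[C@H]1c1ccccc1 | intermediate
10 | (S)-3,5-bis(benzyloxy)-7-methoxychroman-2-one | COc1cc(OCc2ccccc2)c2c(c1)OC(=O)[C@@H](OCc1ccccc1)C2 | intermediate
11 | (S)-3-(benzyloxy)-4-[2-(benzyloxy)-6-hydroxy-4-methoxyphenyl]butan-2-one (not isolated) | COc1cc(O)c(C[C@H](OCc2ccccc2)C(C)=O)c(OCc2ccccc2)c1 | intermediate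
12 | (S)-3-(benzyloxy)-2-[2-(benzyloxy)-3-hydroxy-3-methylbutyl]-5-methoxyphenol | COc1cc(O)c(C[C@H](OCc2ccccc2)C(C)(C)O)c(OCc2ccccc2)c1 | intermediate
13 | (S)-3,5-bis(benzyloxy)-7-methoxy-2,2-dimethylchroman | COc1cc(OCc2ccccc2)c2c(c1)OC(C)(C)[C@@H](OCc1ccccc1)C2 | intermediate
14 | (S)-7-methoxy-2,2-dimethylchroman-3,5-diol | COc1cc(O)c2c(c1)OC(C)(C)[C@@H](O)C2 | intermediate
15 | (S)-3,5-bis[(tert-butyldimethylsilyl)oxy]-7-methoxy-2,2-dimethylchroman | COc1cc(O[Si](C)(C)C(C)(C)C)c2c(c1)OC(C)(C)[C@@H](O[Si](C)(C)C(C)(C)C)C2 | intermediate
16 | (S)-8-bromo-3,5-bis[(tert-butyldimethylsilyl)oxy]-7-methoxy-2,2-dimethylchroman | COc1cc(O[Si](C)(C)C(C)(C)C)c2c(c1Br)OC(C)(C)[C@@H](O[Si](C)(C)C(C)(C)C)C2 | intermediate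
17 | 4-[(tert-butyldimethylsilyl)oxy]benzaldehyde | O=Cc1ccc(O[Si](C)(C)C(C)(C)C)cc1 | starting material
18 | diethyl {2-[methoxy(methyl)amino]-2-oxoethyl}phosphonate | CCOP(=O)(CC(=O)N(C)OC)OCC | starting material
19 | (E)-3-{4-[(tert-butyldimethylsilyl)oxy]phenyl}-N-methoxy-N-methylprop-2-enamide | CON(C)C(=O)/C=C/c1ccc(O[Si](C)(C)C(C)(C)C)cc1 | intermediate
20 | (S)-3,5-bis[(tert-butyldimethylsilyl)oxy]-7-methoxy-2,2-dimethylchroman-8-yllithium (not isolated) | COc1cc(O[Si](C)(C)C(C)(C)C)c2c(c1[Li])OC(C)(C)[C@@H](O[Si](C)(C)C(C)(C)C)C2 | intermediate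
21 | (E)-1-{(3S)-3,5-bis[(tert-butyldimethylsilyl)oxy]-7-methoxy-2,2-dimethylchroman-8-yl}-3-{4-[(tert-butyldimethylsilyl)oxy]phenyl}prop-2-en-1-one | COc1cc(O[Si](C)(C)C(C)(C)C)c2c(c1C(=O)/C=C/c1ccc(O[Si](C)(C)C(C)(C)C)cc1)OC(C)(C)[C@@H](O[Si](C)(C)C(C)(C)C)C2 | intermediate
22 | (E)-1-[(3S)-3,5-dihydroxy-7-methoxy-2,2-dimethylchroman-8-yl]-3-(4-hydroxyphenyl)prop-2-en-1-one | COc1cc(O)c2c(c1C(=O)/C=C/c1ccc(O)cc1)OC(C)(C)[C@@H](O)C2 | target

**Step count**

Total step count: 13. Longest linear sequence: 12 (steps 1–10, 12 and 13); step 11 is the side branch.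

**Steps most likely to fail**

Step 5. Slow deprotonation of the alpha-benzyloxy acyl ammonium ion would let O-acylation of the phenol and self-condensation of the quinone methide take over. Weak facial discrimination, or base-induced enolisation of the lactone, would erode the enantiopurity. The fallback uses known chemistry only, sets out from 3 and comes back at 14. Excess 2-methylprop-1-enylmagnesium bromide adds to aldehyde 3 to give racemic 3-(benzyloxy)-2-(1-hydroxy-3-methylbut-2-en-1-yl)-5-methoxyphenol F1. Pyridinium p-toluenesulfonate in warm toluene then brings about dehydration and oxa-6π electrocyclisation to 5-(benzyloxy)-7-methoxy-2,2-dimethyl-2H-chromene F2. Jacobsen–Katsuki epoxidation follows, with (S,S)-[N,N'-bis(3,5-di-tert-butylsalicylidene)-1,2-cyclohexanediaminato]manganese chloride, NaOCl and 4-phenylpyridine N-oxide at 0 °C. 2,2-Dimethylchromenes are the classical substrates for this reaction, which should give (3S,4S)-5-(benzyloxy)-3,4-epoxy-7-methoxy-2,2-dimethylchroman F3. Hydrogenolysis (H2, Pd/C) cleaves the benzylic C4–O bond and the benzyl ether together, leaving the C3–O bond intact, to reach 14.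

Step 7. Ionisation at C2 is slowed by the adjacent benzyloxy group. A 1,2-hydride shift from C3 or proton loss from C3 may then compete with ring closure and erase the stereocentre, and forcing acid could also cause benzyl migration on the electron-rich ring. The fallback sets out from 12 and comes back at 13. The phenol is triflated selectively (PhNTf2, Et3N, CH2Cl2; the tertiary alcohol does not react) to give (S)-3-(benzyloxy)-2-[2-(benzyloxy)-3-hydroxy-3-methylbutyl]-5-methoxyphenyl trifluoromethanesulfonate F4. An intramolecular Buchwald–Hartwig-type C–O coupling (Pd(OAc)2, 2-(di-tert-butylphosphino)-1,1'-binaphthyl, Cs2CO3, toluene, 80 °C) then joins the tertiary alkoxide oxygen to C8a. This coupling is known for tertiary alcohols closing 2,2-dimethylchromans. O1 then stems from the alcohol and no cation arises next to C3.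

Step 10. Poor site selectivity between C6 and C8 would lead toward the C6-acyl regioisomer of the target. Over-bromination of the trioxygenated ring is a second concern. The fallback sets out from 14 and comes back at 16, and replaces steric control by electronic control from a free phenol. Diol 14 is brominated with n-Bu4NBr3 in CH2Cl2/MeOH at low temperature, a reagent known for para-selective monobromination of phenols. C8 is the position para to the C5 hydroxyl, so this should give (S)-8-bromo-7-methoxy-2,2-dimethylchroman-3,5-diol F5. Bis-silylation under the conditions of step 9 then gives 16.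

**Further compounds**

F1 | step 5 | 3-(benzyloxy)-2-(1-hydroxy-3-methylbut-2-en-1-yl)-5-methoxyphenol (racemic) | COc1cc(O)c(C(O)C=C(C)C)c(OCc2ccccc2)c1
F2 | step 5 | 5-(benzyloxy)-7-methoxy-2,2-dimethyl-2H-chromene | COc1cc(OCc2ccccc2)c2C=CC(C)(C)Oc2c1
F3 | step 5 | (3S,4S)-5-(benzyloxy)-3,4-epoxy-7-methoxy-2,2-dimethylchroman | COc1cc(OCc2ccccc2)c2c(c1)OC(C)(C)[C@H]1O[C@H]12
F4 | step 7 | (S)-3-(benzyloxy)-2-[2-(benzyloxy)-3-hydroxy-3-methylbutyl]-5-methoxyphenyl trifluoromethanesulfonate | COc1cc(OS(=O)(=O)C(F)(F)F)c(C[C@H](OCc2ccccc2)C(C)(C)O)c(OCc2ccccc2)c1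
F5 | step 10 | (S)-8-bromo-7-methoxy-2,2-dimethylchroman-3,5-diol | COc1cc(O)c2c(c1Br)OC(C)(C)[C@@H](O)C2
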